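If the partner of a flask goes completely into adducts, two balances close the flask. Starting material is counted once in each of its forms, and partner once in each mono adduct and twice in the bis adduct.

| setting | oak | larch | Wednesday's | Friday's |
|---|---|---|---|---|
| starting material | 0.20 M | 0.20 M | 0.20 M | 0.20 M |
| partner | 0.24 M | 0.65 M | 0.220 M | 0.550 M |
| remark | run made earlier | run made earlier |  |  |
| time |  |  | 4.0 d | 4.0 d |

| run | time / d | starting material / % | single product / % | bis adduct / % | other mono adduct / % |
|---|---|---|---|---|---|
| oak | 0.500 | 7 | 62 | 23 | 2 |
| oak | 1.04 | 8 | 67 | 29 | 0 |
| oak | 1.25 | 6 | 65 | 29 | 0 |
| oak | 2.08 | 8 | 66 | 25 | 0 |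
| oak | 2.50 | 6 | 66 | 28 | 7 |
| oak | 3.00 | 6 | 66 | 29 | 1 |
| larch | 0.500 | 0 | 48 | 53 | 0 |
| larch | 1.04 | 0 | 35 | 65 | 0 |
| larch | 1.25 | 1 | 30 | 68 | 0 |
| larch | 2.08 | 0 | 14 | 83 | 2 |
| larch | 2.50 | 1 | 13 | 88 | 1 |
| larch | 3.00 | 0 | 8 | 88 | 0 |

(readings scatter by 2 percentage points)

1. which of these there is most of at the end, counted by the starting material in it, Wednesday's (single product / other mono adduct / starting material / bis adduct)
2. which of these there is most of at the end, counted by the starting material in it, Friday's (single product / other mono adduct / starting material / bis adduct)
3. final amount of the leader among these, as a percentage of the starting material charged, in Wednesday's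
4. final amount of the leader among these, as a percentage of the starting material charged, in Friday's



Subtracting the balances, Wednesday's charge gives 10 percentage points. This number is the excess gap: the charged ratio of [partner] to [starting material] less one, which equals bis adduct minus starting material, in points of the starting material charged, once partner has gone into adducts.

The gap leaves open where on that line the flask stops, so two extremes bracket Wednesday's. If the second addition waits for the first to finish, the flask holds 10.0 % bis adduct, 90.0 % mono adducts and no starting material. If each molecule reacting goes straight on to bis adduct, it holds 55.0 % bis adduct and 45.0 % starting material.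

The oak run shows which end is nearer: its gap is 20 points, its last reading gives 23 points, and its starting material reads 6 %. Wednesday's has less partner, so its starting material is expected above that reading. Each point of starting material costs two points of mono adduct, one for itself and one for the bis adduct tied to it. The mono adducts together are therefore expected below 78.0 %, and by the gap they stay ahead of bis adduct while starting material is under 26.7 %. The oak run's reading of 6 % lies under that line, and Wednesday's partner differs from the oak run's by 0.0200 M, so the mono adducts are expected to lead Wednesday's. Among them, the oak run's last reading gives single product 66 % and other mono adduct 1 %.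

Friday's ratio of 2.75 exceeds the two equivalents that bis adduct takes, so the gap does not apply there. In the larch run, single product reads 48 % at 0.500 d and 8 % at 3.00 d, so bis adduct is expected to lead Friday's.

The forecast gives single product at 67 % for Wednesday's and bis adduct at 91 % for Friday's, reading the oak run thus: “the plateau is partner exhaustion, not equilibrium”.

The simulation gives single product at 61.2 % for Wednesday's and bis adduct at 87.5 % for Friday's.

    partner → decomposition product (k = 3.00 × 10⁻⁴ h⁻¹)
    starting material + partner → other mono adduct + by-product (k = 2.50 M⁻¹ h⁻¹)
    partner + other mono adduct → bis adduct + by-product (k = 19.0 M⁻¹ h⁻¹)
    partner + single product → bis adduct + by-product (k = 0.0870 M⁻¹ h⁻¹)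
    starting material + partner → single product + by-product (k = 6.20 M⁻¹ h⁻¹)

Wednesday's ends with partner at 0 % of its charge and bis adduct minus starting material at 10 points, on the gap. Its starting material of 13.0 % leaves the mono adducts 64.0 % by the gap, and they stand at 64.0 %, of which 2.87 % is other mono adduct. Friday's bis adduct leads because of the conversion of partner + single product into bis adduct + by-product: Friday's run without that step ends at 28.7 % bis adduct instead of 87.5 %, and bis adduct no longer leads.

For the neighbour of Wednesday's charged with 0.055 M of partner, the gap is −73 points. That flask ends with partner at 0 % of its charge, bis adduct 2.03 % and starting material 75 %, a difference of −73 points.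

(All runs were computed for substances that don't exist, and the scatter is random.)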